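Everything rests on cutting the O1–C7 and O1–C2 bonds of the oxepin-2-one ring, which turns the lactone back into a cyclohexanone. The feature exploited is C7: a fully substituted ring carbon bound to O1 and to the carbinol carbon C1′, exactly what a quaternary ketone α-carbon becomes after migrating to oxygen. A single Baeyer–Villiger oxidation therefore builds the seven-membered ring, makes the hindered tertiary ester without an acylation and passes on the C7/C1′ stereo pair unchanged. Its precursor is a resolved, silylated aldol, (2R)-2-[(1R)-3-benzyloxy-1-(triethylsilyloxy)propyl]-2-methylcyclohexanone, from 2-methylcyclohexanone and 3-(benzyloxy)propanal. Both Z-alkenyl chains are attached afterwards by Negishi couplings.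

Key step: step 5

Remark: commercial 2-methylcyclohexanone is racemic and loses its stereocentre on enolisation; the two stereocentres arise as a racemic pair in step 2 and the absolute configuration is fixed by the resolution in step 3, to be confirmed through the α-methoxy-α-(trifluoromethyl)phenylacetates of the carbinol. Lactone atoms are numbered O1, C2 (carbonyl) to C7; C1′ is the carbinol carbon on C7.

Step 1
Reactants: 1 2-methylcyclohexanone
Product: 2 1-methyl-2-(trimethylsilyloxy)cyclohex-1-ene
Conditions: Me3SiCl, NaI, Et3N, MeCN, rt; fractional distillation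
Reagents that add atoms: chlorotrimethylsilane, C[Si](C)(C)Cl
Why: Silylation by Me3SiI made in the flask is reversible under these conditions, so the more substituted enol ether should predominate (thermodynamic silyl enol ether formation); the minor regioisomer is removed by distillation.

Step 2
Reactants: 2 1-methyl-2-(trimethylsilyloxy)cyclohex-1-ene; 3 3-(benzyloxy)propanal
Product: 5 rac-(2R*)-2-[(1R*)-3-(benzyloxy)-1-hydroxypropyl]-2-methylcyclohexan-1-one, via lithium 2-methylcyclohex-1-en-1-olate 4 (not isolated)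
Conditions: MeLi (1.0 equiv), THF, 0 °C → rt; then 3, −78 °C, short contact; AcOH, −78 °C
Reagents that add atoms: none
Why: MeLi cleaves the O–Si bond to the regiodefined tetrasubstituted lithium enolate, which should add to the aldehyde through a closed six-membered chair (aldehyde chain equatorial, methyl held on the oxygen side of the enolate by the ring), placing methyl and hydroxyl syn along C1–C2–C1′, i.e. the (2R*,1′R*) pair (lithium enolate aldol addition); the cold acidic quench prevents retro-aldol equilibration and minor isomers are removed by chromatography.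

Step 3
Reactants: 5 rac-(2R*)-2-[(1R*)-3-(benzyloxy)-1-hydroxypropyl]-2-methylcyclohexan-1-one
Product: 6 (2R)-2-[(1R)-3-(benzyloxy)-1-hydroxypropyl]-2-methylcyclohexan-1-one
Conditions: preparative supercritical-fluid chromatography, amylose tris(3,5-dimethylphenylcarbamate) on silica, CO2/MeOH, 35 °C
Reagents that add atoms: none
Why: The free hydroxyl and the aryl ether give the handles for separating the enantiomers on a carbamoylated polysaccharide phase (resolution by chiral chromatography), which fixes the absolute configuration of both stereocentres at once without making or breaking a bond.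

Step 4
Reactants: 6 (2R)-2-[(1R)-3-(benzyloxy)-1-hydroxypropyl]-2-methylcyclohexan-1-one
Product: 7 (2R)-2-[(1R)-3-(benzyloxy)-1-(triethylsilyloxy)propyl]-2-methylcyclohexan-1-one
Conditions: Et3SiOTf, 2,6-lutidine, CH2Cl2, −78 → 0 °C
Reagents that add atoms: triethylsilyl trifluoromethanesulfonate, CC[Si](CC)(CC)OS(=O)(=O)C(F)(F)F
Why: The silyl triflate silylates the hindered secondary alcohol quickly and the weak, hindered base avoids retro-aldol cleavage (silyl ether formation); triethylsilyl is chosen because it can later be removed next to the fully substituted carbon under mild acidic fluoride.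

Step 5
Reactants: 7 (2R)-2-[(1R)-3-(benzyloxy)-1-(triethylsilyloxy)propyl]-2-methylcyclohexan-1-one
Product: 9 (7R)-7-[(1R)-3-(benzyloxy)-1-(triethylsilyloxy)propyl]-7-methyloxepan-2-one, via peroxyhemiketal 8 (not isolated)
Conditions: mCPBA (3 equiv), NaHCO3, CH2Cl2, 0 °C → rt, dark
Reagents that add atoms: 3-chloroperbenzoic acid, O=C(OO)c1cccc(Cl)c1
Why: The peracid adds to the ketone to give peroxyhemiketal 8, and the fully substituted α-carbon, the group best able to carry positive charge and aligned antiperiplanar to the O–O bond, shifts from carbon to oxygen as 3-chlorobenzoate leaves (Baeyer–Villiger oxidation of a 2,2-disubstituted cyclohexanone). The seven-membered ring is not closed by a cyclisation: it arises by 1,2-migration within the six-membered ketone, which inserts O1 between the carbonyl carbon and the quaternary carbon and forms the O1–C2 and O1–C7 bonds together. No stereocentre is created; the migrating carbon keeps its configuration, so the quaternary aldol centre becomes the tertiary C7–O centre as (R) and C1′ is untouched. The selectivity needed is regioselectivity of migration, secured by the much higher migratory aptitude of the quaternary carbon over the ring methylene on the other side, even with a silyloxy group one carbon away. Chemoselectivity is secured by the substrate, which holds no alkene and only benzyl and silyl ethers that are inert to buffered peracid.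

Step 6
Reactants: 9 (7R)-7-[(1R)-3-(benzyloxy)-1-(triethylsilyloxy)propyl]-7-methyloxepan-2-one
Product: 10 (7R)-7-[(1R)-3-hydroxy-1-(triethylsilyloxy)propyl]-7-methyloxepan-2-one
Conditions: H2 (1 atm), 10% Pd/C, EtOAc, rt
Reagents that add atoms: none
Why: Hydrogenolysis of the benzyl ether is clean at this stage because the molecule holds no alkene, and the lactone and silyl ether are inert in ethyl acetate (catalytic hydrogenolysis).

Step 7
Reactants: 10 (7R)-7-[(1R)-3-hydroxy-1-(triethylsilyloxy)propyl]-7-methyloxepan-2-one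
Product: 11 (7R)-7-[(1R)-3-iodo-1-(triethylsilyloxy)propyl]-7-methyloxepan-2-one
Conditions: PPh3, imidazole, I2, CH2Cl2, 0 °C → rt
Reagents that add atoms: iodine, II
Why: The alkoxyphosphonium ion of the unhindered primary alcohol is displaced by iodide in an SN2 step (Appel-type iodination), leaving the silyl ether and the lactone untouched.

Step 8
Reactants: 12 but-2-yn-1-ol
Product: 14 (2Z)-3-iodobut-2-en-1-ol, via sodium alkenylalanate 13 (not isolated)
Conditions: NaAlH2(OCH2CH2OCH3)2, THF, 0 °C → rt; then I2, −78 → 0 °C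
Reagents that add atoms: iodine, II
Why: The alkoxide-bound aluminium hydride adds trans across the alkyne with hydride at C2 and aluminium at C3, held cis to the CH2O group in a five-membered ring, and iodine replaces aluminium with retention (hydroxyl-directed trans-hydroalumination–iodination), which sets the Z geometry with iodine cis to CH2OH.

Step 9
Reactants: 14 (2Z)-3-iodobut-2-en-1-ol
Product: 15 tert-butyl{[(2Z)-3-iodobut-2-en-1-yl]oxy}dimethylsilane
Conditions: t-BuMe2SiCl, imidazole, CH2Cl2, rt
Reagents that add atoms: tert-butylchlorodimethylsilane, CC(C)(C)[Si](C)(C)Cl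
Why: Silylation of the primary allylic alcohol (silyl ether formation) removes the acidic proton that would quench the zinc reagent in the next step.

Step 10
Reactants: 11 (7R)-7-[(1R)-3-iodo-1-(triethylsilyloxy)propyl]-7-methyloxepan-2-one; 15 tert-butyl{[(2Z)-3-iodobut-2-en-1-yl]oxy}dimethylsilane
Product: 17 (7R)-7-[(1R,4Z)-6-(tert-butyldimethylsilyloxy)-4-methyl-1-(triethylsilyloxy)hex-4-en-1-yl]-7-methyloxepan-2-one, via alkylzinc iodide 16 (not isolated)
Conditions: Zn dust (activated with BrCH2CH2Br and Me3SiCl), LiCl, THF, 30 °C; then 15, Pd(PPh3)4 (5 mol %), THF, rt → 40 °C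
Reagents that add atoms: none
Why: Zinc inserts into the primary C–I bond without touching the lactone or the silyl ethers, and the alkylzinc iodide couples with the alkenyl iodide at zerovalent palladium with retention of alkene geometry (Negishi sp3–sp2 coupling), so the chain ends up cis to the CH2O group (4Z).

Step 11
Reactants: 17 (7R)-7-[(1R,4Z)-6-(tert-butyldimethylsilyloxy)-4-methyl-1-(triethylsilyloxy)hex-4-en-1-yl]-7-methyloxepan-2-one
Product: 21 (7R)-7-[(1R,4Z)-6-(tert-butyldimethylsilyloxy)-4-methyl-1-(triethylsilyloxy)hex-4-en-1-yl]-7-methyl-6,7-dihydrooxepin-2(5H)-one, via lithium lactone enolate 18 (not isolated), via α-phenylselanyl lactone 19 (not isolated), via selenoxide 20 (not isolated)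
Conditions: LiN(iPr)2, THF, −78 °C; PhSeBr (1.05 equiv), −78 °C; then NaIO4, NaHCO3, THF/MeOH/H2O, 0 °C → rt
Reagents that add atoms: none
Why: The lactone enolate is selenenylated at C3 and the derived selenoxide undergoes syn-elimination toward C4, the only carbon with β-hydrogens, giving the ring alkene whose cis geometry is enforced by the seven-membered ring (selenoxide elimination); one equivalent of PhSeBr at −78 °C and periodate as oxidant spare the trisubstituted alkene.

Step 12
Reactants: 21 (7R)-7-[(1R,4Z)-6-(tert-butyldimethylsilyloxy)-4-methyl-1-(triethylsilyloxy)hex-4-en-1-yl]-7-methyl-6,7-dihydrooxepin-2(5H)-one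
Product: 22 (7R)-3-iodo-7-[(1R,4Z)-6-(tert-butyldimethylsilyloxy)-4-methyl-1-(triethylsilyloxy)hex-4-en-1-yl]-7-methyl-6,7-dihydrooxepin-2(5H)-one
Conditions: I2 (3 equiv), pyridine/CH2Cl2 (1:1), DMAP (0.2 equiv), rt, dark
Reagents that add atoms: iodine, II
Why: The amine adds to C4 of the enoate, the resulting ester enolate is iodinated at C3 and the amine is expelled again (addition–elimination α-iodination of the Baylis–Hillman type, established for cyclic enones and α,β-unsaturated lactones); in the dark iodine should neither add to nor isomerise the isolated trisubstituted alkene.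

Step 13
Reactants: 23 3-(tert-butyldimethylsilyloxy)propanal; 24 ethyl 2-[bis(2,2,2-trifluoroethoxy)phosphoryl]propanoate
Product: 26 ethyl (2Z)-5-(tert-butyldimethylsilyloxy)-2-methylpent-2-enoate, via potassium phosphonate carbanion 25 (not isolated)
Conditions: 24, KN(SiMe3)2, 18-crown-6, THF, −78 °C; then 23, −78 °C
Reagents that add atoms: none
Why: With the electron-poor bis(trifluoroethyl) phosphonate and a dissociated potassium counter-ion, elimination from the kinetically formed adduct outruns its equilibration, so the ester ends up cis to the chain (Still–Gennari variant of the Horner–Wadsworth–Emmons olefination), which sets the Z geometry of the west alkene.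

Step 14
Reactants: 26 ethyl (2Z)-5-(tert-butyldimethylsilyloxy)-2-methylpent-2-enoate
Product: 27 (2Z)-5-(tert-butyldimethylsilyloxy)-2-methylpent-2-en-1-ol
Conditions: i-Bu2AlH (2.5 equiv), CH2Cl2, −78 °C; aqueous potassium sodium tartrate
Reagents that add atoms: none
Why: The aluminium hydride reduces the enoate by 1,2-addition to the allylic alcohol without touching the alkene or its geometry (hydride reduction of an ester).

Step 15
Reactants: 27 (2Z)-5-(tert-butyldimethylsilyloxy)-2-methylpent-2-en-1-ol
Product: 28 (2Z)-5-(tert-butyldimethylsilyloxy)-2-methylpent-2-en-1-yl acetate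
Conditions: Ac2O, pyridine, DMAP (cat.), CH2Cl2, 0 °C → rt
Reagents that add atoms: acetic anhydride, CC(=O)OC(C)=O
Why: Nucleophilic catalysis by DMAP acetylates the primary allylic alcohol (acylation), installing the acetate of the target early, where it costs no step on the main line.

Step 16
Reactants: 28 (2Z)-5-(tert-butyldimethylsilyloxy)-2-methylpent-2-en-1-yl acetate
Product: 29 (2Z)-5-hydroxy-2-methylpent-2-en-1-yl acetate
Conditions: HF·pyridine, pyridine, THF, 0 °C → rt
Reagents that add atoms: none
Why: Buffered acidic fluoride cleaves the primary silyl ether (fluoride-mediated desilylation) and, unlike basic fluoride, neither removes nor transfers the acetate.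

Step 17
Reactants: 29 (2Z)-5-hydroxy-2-methylpent-2-en-1-yl acetate
Product: 30 (2Z)-5-iodo-2-methylpent-2-en-1-yl acetate
Conditions: PPh3, imidazole, I2, CH2Cl2, 0 °C → rt
Reagents that add atoms: iodine, II
Why: The primary homoallylic alcohol is converted through its alkoxyphosphonium ion by SN2 displacement with iodide (Appel-type iodination), conditions under which the allylic acetate and the alkene geometry are stable.

Step 18
Reactants: 30 (2Z)-5-iodo-2-methylpent-2-en-1-yl acetate; 22 (7R)-3-iodo-7-[(1R,4Z)-6-(tert-butyldimethylsilyloxy)-4-methyl-1-(triethylsilyloxy)hex-4-en-1-yl]-7-methyl-6,7-dihydrooxepin-2(5H)-one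
Product: 32 (2Z)-5-{(7R)-7-[(1R,4Z)-6-(tert-butyldimethylsilyloxy)-4-methyl-1-(triethylsilyloxy)hex-4-en-1-yl]-7-methyl-2-oxo-2,5,6,7-tetrahydrooxepin-3-yl}-2-methylpent-2-en-1-yl acetate, via homoallylic zinc iodide 31 (not isolated)
Conditions: 30, Zn dust, LiCl, THF, 25 °C; then 22, Pd2(dba)3 (2.5 mol %), P(2-furyl)3 (10 mol %), THF/DMF, rt
Reagents that add atoms: none
Why: Oxidative addition of zerovalent palladium to the electron-poor C3–I bond is fast, and transmetalation from the primary alkylzinc followed by reductive elimination forms the C3–CH2 bond with all alkene geometries untouched (Negishi sp2–sp3 coupling of an α-iodoenoate); the weakly donating tri(2-furyl)phosphine and room temperature are chosen so that the allylic acetate is not ionised while iodide remains.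

Step 19
Reactants: 32 (2Z)-5-{(7R)-7-[(1R,4Z)-6-(tert-butyldimethylsilyloxy)-4-methyl-1-(triethylsilyloxy)hex-4-en-1-yl]-7-methyl-2-oxo-2,5,6,7-tetrahydrooxepin-3-yl}-2-methylpent-2-en-1-yl acetate
Product: 33 (2Z)-5-{(7R)-7-[(1R,4Z)-1,6-dihydroxy-4-methylhex-4-en-1-yl]-7-methyl-2-oxo-2,5,6,7-tetrahydrooxepin-3-yl}-2-methylpent-2-en-1-yl acetate (CNP0286404.1)
Conditions: HF·pyridine, pyridine, THF, 0 °C → rt
Reagents that add atoms: none
Why: Mildly acidic fluoride cleaves the primary tert-butyldimethylsilyl ether and the hindered triethylsilyl ether (fluoride-mediated desilylation) while the allylic acetate, the enoate and both Z-alkenes persist; basic fluoride is avoided so that the lactone acyl group cannot shift from O1 to the freed C1′ oxygen.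

Compound list
1 | 2-methylcyclohexanone (racemic) | CC1CCCCC1=O | starting material
2 | 1-methyl-2-(trimethylsilyloxy)cyclohex-1-ene | CC1=C(O[Si](C)(C)C)CCCC1 | intermediate
3 | 3-(benzyloxy)propanal | O=CCCOCc1ccccc1 | starting material
4 | lithium 2-methylcyclohex-1-en-1-olate | CC1=C([O-])CCCC1.[Li+] | intermediate (not isolated)
5 | rac-(2R*)-2-[(1R*)-3-(benzyloxy)-1-hydroxypropyl]-2-methylcyclohexan-1-one (racemate; one enantiomer drawn) | O=C1CCCC[C@]1(C)[C@H](O)CCOCc1ccccc1 | intermediate
6 | (2R)-2-[(1R)-3-(benzyloxy)-1-hydroxypropyl]-2-methylcyclohexan-1-one | O=C1CCCC[C@]1(C)[C@H](O)CCOCc1ccccc1 | intermediate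
7 | (2R)-2-[(1R)-3-(benzyloxy)-1-(triethylsilyloxy)propyl]-2-methylcyclohexan-1-one | O=C1CCCC[C@]1(C)[C@H](O[Si](CC)(CC)CC)CCOCc1ccccc1 | intermediate (key-step precursor)
8 | peroxyhemiketal of 7 (C1 bears OH and 3-chlorobenzoylperoxy; C1 configuration undefined) | OC1(OOC(=O)c2cccc(Cl)c2)CCCC[C@]1(C)[C@H](O[Si](CC)(CC)CC)CCOCc1ccccc1 | intermediate (not isolated)
9 | (7R)-7-[(1R)-3-(benzyloxy)-1-(triethylsilyloxy)propyl]-7-methyloxepan-2-one | O=C1CCCC[C@](C)([C@H](O[Si](CC)(CC)CC)CCOCc2ccccc2)O1 | intermediate (key-step product)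
10 | (7R)-7-[(1R)-3-hydroxy-1-(triethylsilyloxy)propyl]-7-methyloxepan-2-one | O=C1CCCC[C@](C)([C@H](O[Si](CC)(CC)CC)CCO)O1 | intermediate
11 | (7R)-7-[(1R)-3-iodo-1-(triethylsilyloxy)propyl]-7-methyloxepan-2-one | O=C1CCCC[C@](C)([C@H](O[Si](CC)(CC)CC)CCI)O1 | intermediate
12 | but-2-yn-1-ol | CC#CCO | starting material
13 | sodium 2,2-bis(2-methoxyethoxy)-3-methyl-2,5-dihydro-1,2-oxaluminol-2-uide (cyclic alkenylalanate) | CC1=CCO[Al-]1(OCCOC)OCCOC.[Na+] | intermediate (not isolated)
14 | (2Z)-3-iodobut-2-en-1-ol | C/C(I)=C/CO | intermediate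
15 | tert-butyl{[(2Z)-3-iodobut-2-en-1-yl]oxy}dimethylsilane | C/C(I)=C/CO[Si](C)(C)C(C)(C)C | intermediate
16 | alkylzinc iodide from 11 (C–I replaced by C–ZnI) | O=C1CCCC[C@](C)([C@H](O[Si](CC)(CC)CC)CC[Zn]I)O1 | intermediate (not isolated)
17 | (7R)-7-[(1R,4Z)-6-(tert-butyldimethylsilyloxy)-4-methyl-1-(triethylsilyloxy)hex-4-en-1-yl]-7-methyloxepan-2-one | O=C1CCCC[C@](C)([C@H](O[Si](CC)(CC)CC)CC/C(C)=C\CO[Si](C)(C)C(C)(C)C)O1 | intermediate
18 | lithium enolate of 17 (C2–O−, C2=C3) | [Li+].[O-]C1=CCCC[C@](C)([C@H](O[Si](CC)(CC)CC)CC/C(C)=C\CO[Si](C)(C)C(C)(C)C)O1 | intermediate (not isolated)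
19 | 3-(phenylselanyl) derivative of 17 (C3 epimers) | O=C1C([Se]c2ccccc2)CCC[C@](C)([C@H](O[Si](CC)(CC)CC)CC/C(C)=C\CO[Si](C)(C)C(C)(C)C)O1 | intermediate (not isolated)
20 | selenoxide of 19 | O=C1C([Se](=O)c2ccccc2)CCC[C@](C)([C@H](O[Si](CC)(CC)CC)CC/C(C)=C\CO[Si](C)(C)C(C)(C)C)O1 | intermediate (not isolated)
21 | (7R)-7-[(1R,4Z)-6-(tert-butyldimethylsilyloxy)-4-methyl-1-(triethylsilyloxy)hex-4-en-1-yl]-7-methyl-6,7-dihydrooxepin-2(5H)-one | O=C1C=CCC[C@](C)([C@H](O[Si](CC)(CC)CC)CC/C(C)=C\CO[Si](C)(C)C(C)(C)C)O1 | intermediate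
22 | (7R)-3-iodo-7-[(1R,4Z)-6-(tert-butyldimethylsilyloxy)-4-methyl-1-(triethylsilyloxy)hex-4-en-1-yl]-7-methyl-6,7-dihydrooxepin-2(5H)-one | O=C1C(I)=CCC[C@](C)([C@H](O[Si](CC)(CC)CC)CC/C(C)=C\CO[Si](C)(C)C(C)(C)C)O1 | intermediate
23 | 3-(tert-butyldimethylsilyloxy)propanal | O=CCCO[Si](C)(C)C(C)(C)C | starting material
24 | ethyl 2-[bis(2,2,2-trifluoroethoxy)phosphoryl]propanoate | CCOC(=O)C(C)P(=O)(OCC(F)(F)F)OCC(F)(F)F | starting material
25 | potassium salt of the carbanion of 24 | CCOC(=O)[C-](C)P(=O)(OCC(F)(F)F)OCC(F)(F)F.[K+] | intermediate (not isolated)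
26 | ethyl (2Z)-5-(tert-butyldimethylsilyloxy)-2-methylpent-2-enoate | CCOC(=O)/C(C)=C\CCO[Si](C)(C)C(C)(C)C | intermediate
27 | (2Z)-5-(tert-butyldimethylsilyloxy)-2-methylpent-2-en-1-ol | OC/C(C)=C\CCO[Si](C)(C)C(C)(C)C | intermediate
28 | (2Z)-5-(tert-butyldimethylsilyloxy)-2-methylpent-2-en-1-yl acetate | CC(=O)OC/C(C)=C\CCO[Si](C)(C)C(C)(C)C | intermediate
29 | (2Z)-5-hydroxy-2-methylpent-2-en-1-yl acetate | CC(=O)OC/C(C)=C\CCO | intermediate
30 | (2Z)-5-iodo-2-methylpent-2-en-1-yl acetate | CC(=O)OC/C(C)=C\CCI | intermediate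
31 | [(3Z)-5-acetoxy-4-methylpent-3-en-1-yl]zinc iodide | CC(=O)OC/C(C)=C\CC[Zn]I | intermediate (not isolated)
32 | (2Z)-5-{(7R)-7-[(1R,4Z)-6-(tert-butyldimethylsilyloxy)-4-methyl-1-(triethylsilyloxy)hex-4-en-1-yl]-7-methyl-2-oxo-2,5,6,7-tetrahydrooxepin-3-yl}-2-methylpent-2-en-1-yl acetate | CC(=O)OC/C(C)=C\CCC1=CCC[C@](C)([C@H](O[Si](CC)(CC)CC)CC/C(C)=C\CO[Si](C)(C)C(C)(C)C)OC1=O | intermediate
33 | (2Z)-5-{(7R)-7-[(1R,4Z)-1,6-dihydroxy-4-methylhex-4-en-1-yl]-7-methyl-2-oxo-2,5,6,7-tetrahydrooxepin-3-yl}-2-methylpent-2-en-1-yl acetate (CNP0286404.1) | CC(=O)OC/C(C)=C\CCC1=CCC[C@](C)([C@H](O)CC/C(C)=C\CO)OC1=O | target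

Total step count: 19
Longest linear sequence: 12 steps (steps 1–7, 10–12, 18 and 19)

Steps most likely to fail

Step 12. Conjugate addition of the amine to the seven-membered enoate may be too slow, so that conversion stalls and long exposure to iodine starts to erode the silyl ethers or the alkene geometry. The fallback sets out from lactone 17 and comes back at 32, replacing steps 11 and 12. Enolate 18, generated as in step 11, is hydroxylated at C3 with 3-phenyl-2-(phenylsulfonyl)oxaziridine to the α-hydroxy lactone F1. Oxidation with 1,1,1-triacetoxy-1,1-dihydro-1,2-benziodoxol-3(1H)-one gives the α-keto lactone F2. Tf2O and 2,6-di-tert-butyl-4-methylpyridine in CH2Cl2 at −78 °C trap its only possible enol (toward C4) as the enol triflate F3. F3 already holds the C3=C4 bond and a leaving group on C3, and is coupled with zinc reagent 31 under the conditions of step 18 to give 32.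

Step 18. Zerovalent palladium may ionise the allylic acetate once the iodoenoate is consumed, leading to reduction or allylic scrambling at the west terminus, and the zinc reagent may be lost by protonolysis. The fallback sets out from alcohol 27 and comes back at 32; the west oxygen travels through the coupling as an ether and is acetylated afterwards. NaH and 4-methoxybenzyl chloride convert 27 into the 4-methoxybenzyl ether F4. Bu4NF frees the homoallylic alcohol F5, and the Appel reaction gives the iodide F6. Zinc insertion as in step 18 gives the zinc reagent F7, which is coupled with 22 to the coupled 4-methoxybenzyl ether F8. DDQ in wet CH2Cl2 releases the allylic alcohol F9, and Ac2O with pyridine gives 32.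

Step 5. Addition of the peracid to a carbonyl group shielded by the quaternary carbon and its silyloxy neighbour may be slow, giving incomplete conversion and loss of the silyl ether on long exposure. The fallback sets out from aldol 6 and comes back at lactone 9; oxidation and protection change places. The free hydroxyl of 6 hydrogen-bonds the peracid and lowers the steric demand, so mCPBA with NaHCO3 should pass through the hydroxy peroxyhemiketal F10 to the hydroxy lactone F11 with the same migration and retention. Et3SiOTf with 2,6-lutidine then gives 9.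

Further compounds
F1 | step 12 | (7R)-3-hydroxy-7-[(1R,4Z)-6-(tert-butyldimethylsilyloxy)-4-methyl-1-(triethylsilyloxy)hex-4-en-1-yl]-7-methyloxepan-2-one (C3 epimers) | O=C1C(O)CCC[C@](C)([C@H](O[Si](CC)(CC)CC)CC/C(C)=C\CO[Si](C)(C)C(C)(C)C)O1
F2 | step 12 | (7R)-7-[(1R,4Z)-6-(tert-butyldimethylsilyloxy)-4-methyl-1-(triethylsilyloxy)hex-4-en-1-yl]-7-methyloxepane-2,3-dione | O=C1C(=O)CCC[C@](C)([C@H](O[Si](CC)(CC)CC)CC/C(C)=C\CO[Si](C)(C)C(C)(C)C)O1
F3 | step 12 | (7R)-7-[(1R,4Z)-6-(tert-butyldimethylsilyloxy)-4-methyl-1-(triethylsilyloxy)hex-4-en-1-yl]-7-methyl-2-oxo-2,5,6,7-tetrahydrooxepin-3-yl trifluoromethanesulfonate | O=C1C(OS(=O)(=O)C(F)(F)F)=CCC[C@](C)([C@H](O[Si](CC)(CC)CC)CC/C(C)=C\CO[Si](C)(C)C(C)(C)C)O1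
F4 | step 18 | tert-butyl({(3Z)-5-[(4-methoxybenzyl)oxy]-4-methylpent-3-en-1-yl}oxy)dimethylsilane | COc1ccc(COC/C(C)=C\CCO[Si](C)(C)C(C)(C)C)cc1
F5 | step 18 | (3Z)-5-[(4-methoxybenzyl)oxy]-4-methylpent-3-en-1-ol | COc1ccc(COC/C(C)=C\CCO)cc1
F6 | step 18 | 1-({[(2Z)-5-iodo-2-methylpent-2-en-1-yl]oxy}methyl)-4-methoxybenzene | COc1ccc(COC/C(C)=C\CCI)cc1
F7 | step 18 | {(3Z)-5-[(4-methoxybenzyl)oxy]-4-methylpent-3-en-1-yl}zinc iodide | COc1ccc(COC/C(C)=C\CC[Zn]I)cc1
F8 | step 18 | (7R)-7-[(1R,4Z)-6-(tert-butyldimethylsilyloxy)-4-methyl-1-(triethylsilyloxy)hex-4-en-1-yl]-3-{(3Z)-5-[(4-methoxybenzyl)oxy]-4-methylpent-3-en-1-yl}-7-methyl-6,7-dihydrooxepin-2(5H)-one | COc1ccc(COC/C(C)=C\CCC2=CCC[C@](C)([C@H](O[Si](CC)(CC)CC)CC/C(C)=C\CO[Si](C)(C)C(C)(C)C)OC2=O)cc1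
F9 | step 18 | (7R)-7-[(1R,4Z)-6-(tert-butyldimethylsilyloxy)-4-methyl-1-(triethylsilyloxy)hex-4-en-1-yl]-3-[(3Z)-5-hydroxy-4-methylpent-3-en-1-yl]-7-methyl-6,7-dihydrooxepin-2(5H)-one | OC/C(C)=C\CCC1=CCC[C@](C)([C@H](O[Si](CC)(CC)CC)CC/C(C)=C\CO[Si](C)(C)C(C)(C)C)OC1=O
F10 | step 5 | peroxyhemiketal of 6 (C1 bears OH and 3-chlorobenzoylperoxy; C1 configuration undefined) | OC1(OOC(=O)c2cccc(Cl)c2)CCCC[C@]1(C)[C@H](O)CCOCc1ccccc1
F11 | step 5 | (7R)-7-[(1R)-3-(benzyloxy)-1-hydroxypropyl]-7-methyloxepan-2-one | O=C1CCCC[C@](C)([C@H](O)CCOCc2ccccc2)O1
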